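**Retrosynthetic overview**
1. Target 25 ⇐ lactone 22 by endgame only (silylene removal, oxidation of C14–OH, acetylation of O9); the C8 ester is already in place.
2. 22 ⇐ acyclic (Z)-enal/propargylic mesylate 20 + CO in one flask: C6–C7 closes the ten-membered ring by an intramolecular Pd/InI allenylmetal addition, then the lactone closes by alkoxycarbonyl-palladium insertion that forms C11–C12.
3. Enabling feature: in the lactone ring O–C6–C7–C11–C12, C11 carries only the exocyclic methylene C13 and C6 is an O-bearing ring carbon trans to C11. So C11=C13 is a disguised terminal alkyne on C7 (homopropargylic alcohol O6–C6–C7–C11≡C13), C12 is CO, and C6–C7 is an aldehyde/propargyl-metal bond inside the ten-membered ring.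
4. 20 ⇐ Nozaki–Hiyama–Kishi union at C9–C10 of (Z)-vinyl iodide 6 (C1–C6, C14, C15; from nerol) with alkynyl aldehyde 10 (C7–C9, C11, C13; from D-erythronolactone acetonide), then silylene, site-selective O7 mesylation and O8 acylation with acid 16.
5. Ring order: 1,3,2-dioxasilinane (temporary) → ten-membered carbocycle → α-methylene-γ-lactone (the last two in step 16).

Key step: step 16

Remark: locants follow germacranolide numbering (ring C1–C10; C11, C12, C13 = lactone α-carbon, carbonyl, exocyclic methylene; C14 = formyl carbon on C10; C15 = methyl on C4). (S)-2-Hydroxy-2-methylbutanoic acid and 2,3-O-isopropylidene-D-erythronolactone are assumed purchasable. PMB = 4-methoxybenzyl.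

**Step 1**
Reactants: 1 nerol
Product: 2 neryl PMB ether
Conditions: NaH, PMBCl, Bu4NI (cat.), THF, 0 °C → rt
Reagents that add atoms: 4-methoxybenzyl chloride, COc1ccc(CCl)cc1
Why: Williamson etherification of the primary allylic alkoxide; the Z-trisubstituted C4=C5 olefin of the target is bought with nerol and is not touched.

**Step 2**
Reactants: 2 neryl PMB ether
Product: 4 (4Z)-6-[(4-methoxybenzyl)oxy]-4-methylhex-4-enal, via epoxide 3 (not isolated)
Conditions: mCPBA (1.05 equiv), CH2Cl2, −15 °C; then H5IO6, THF–H2O, 0 °C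
Reagents that add atoms: 3-chloroperoxybenzoic acid, OOC(=O)c1cccc(Cl)c1
Why: Prilezhaev epoxidation should select the more electron-rich distal olefin (the proximal one is deactivated by the allylic ether oxygen), and periodic acid opens the epoxide at its tertiary carbon and cleaves the glycol (Malaprade cleavage) to the aldehyde that becomes C1.

**Step 3**
Reactants: 4 (4Z)-6-[(4-methoxybenzyl)oxy]-4-methylhex-4-enal
Product: 5 ethyl (2Z,6Z)-2-iodo-8-[(4-methoxybenzyl)oxy]-6-methylocta-2,6-dienoate
Conditions: Ph3P=CHCO2Et, N-iodosuccinimide, CH2Cl2, −20 °C; then 4, −20 °C → rt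
Reagents that add atoms: ethyl (triphenylphosphoranylidene)acetate, CCOC(=O)C=P(c1ccccc1)(c1ccccc1)c1ccccc1; N-iodosuccinimide, O=C1CCC(=O)N1I
Why: Wittig olefination with the stabilised α-iodo ylide made in the flask should give the (Z)-α-iodoacrylate (ester trans to the chain), which fixes the later C1=C10 geometry.

**Step 4**
Reactants: 5 ethyl (2Z,6Z)-2-iodo-8-[(4-methoxybenzyl)oxy]-6-methylocta-2,6-dienoate
Product: 6 (2Z,6Z)-2-iodo-8-[(4-methoxybenzyl)oxy]-6-methylocta-2,6-dien-1-ol
Conditions: iBu2AlH (2.3 equiv), CH2Cl2, −78 °C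
Reagents that add atoms: none
Why: 1,2-reduction of the enoate by the aluminium hydride at low temperature gives the allylic alcohol (future C14–OH) and leaves the vinyl iodide and its geometry intact.

**Step 5**
Reactants: 7 2,3-O-isopropylidene-D-erythronolactone
Product: 8 2,3-O-isopropylidene-D-erythrofuranose (lactol)
Conditions: iBu2AlH (1.1 equiv), CH2Cl2, −78 °C
Reagents that add atoms: none
Why: partial reduction of the γ-lactone stops at the lactol because the tetrahedral aluminate is stable at −78 °C; both stereocentres (future C7 and C8) come from the chiral pool.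

**Step 6**
Reactants: 8 2,3-O-isopropylidene-D-erythrofuranose (lactol)
Product: 9 [(4R,5S)-5-ethynyl-2,2-dimethyl-1,3-dioxolan-4-yl]methanol
Conditions: dimethyl (1-diazo-2-oxopropyl)phosphonate, K2CO3, MeOH, 0 °C → rt
Reagents that add atoms: dimethyl (1-diazo-2-oxopropyl)phosphonate, CC(=O)C(=[N+]=[N-])P(=O)(OC)OC
Why: Seyferth–Gilbert homologation (Ohira–Bestmann variant) of the open hydroxy-aldehyde form of the lactol turns the anomeric carbon into the terminal alkyne C11≡C13; it is run cold so that the α-alkoxy centre (future C7) keeps its configuration.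

**Step 7**
Reactants: 9 [(4R,5S)-5-ethynyl-2,2-dimethyl-1,3-dioxolan-4-yl]methanol
Product: 10 (4S,5S)-5-ethynyl-2,2-dimethyl-1,3-dioxolane-4-carbaldehyde
Conditions: Dess–Martin periodinane, CH2Cl2, 0 °C → rt; used crude
Reagents that add atoms: none
Why: Dess–Martin oxidation under non-basic conditions should give the cis-configured α-alkoxy aldehyde (future C9) without epimerisation.

**Step 8**
Reactants: 6 (2Z,6Z)-2-iodo-8-[(4-methoxybenzyl)oxy]-6-methylocta-2,6-dien-1-ol; 10 (4S,5S)-5-ethynyl-2,2-dimethyl-1,3-dioxolane-4-carbaldehyde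
Product: 11 (1R,2Z,6Z)-1-[(4R,5S)-5-ethynyl-2,2-dimethyl-1,3-dioxolan-4-yl]-2-(hydroxymethyl)-8-[(4-methoxybenzyl)oxy]-6-methylocta-2,6-dien-1-ol
Conditions: CrCl2 (5 equiv), NiCl2 (2 mol%), DMSO, rt
Reagents that add atoms: none
Why: Nozaki–Hiyama–Kishi coupling: the vinylchromium reagent forms with retention of olefin geometry and should add to the α-alkoxy aldehyde in the Felkin–Anh sense (anti to the dioxolane C8–O bond), which sets C9 as R (8,9-anti); the free hydroxyl and the terminal alkyne are tolerated.

**Step 9**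
Reactants: 11 the coupling product of step 8
Product: 12 9,14-O-(di-tert-butylsilanediyl) derivative of 11 (2,2-di-tert-butyl-1,3,2-dioxasilinane across O9 and O14; 7S,8S,9R)
Conditions: tBu2Si(OTf)2, 2,6-lutidine, CH2Cl2, 0 °C
Reagents that add atoms: di-tert-butylsilyl bis(trifluoromethanesulfonate), CC(C)(C)[Si](OS(=O)(=O)C(F)(F)F)(OS(=O)(=O)C(F)(F)F)C(C)(C)C
Why: silylene formation across the 1,3-diol masks O9 and O14 with one fluoride-labile group that is not an allylic ester and so is inert to zerovalent palladium later.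

**Step 10**
Reactants: 12 silylene acetal
Product: 13 7,8-diol (12 without the isopropylidene group; 7S,8S,9R)
Conditions: AcOH–H2O (4:1), 45 °C
Reagents that add atoms: none
Why: acid hydrolysis of the cis-disubstituted dioxolane; the di-tert-butylsilylene and the PMB ether should tolerate aqueous acetic acid.

**Step 11**
Reactants: 13 7,8-diol
Product: 14 7-O-methanesulfonyl derivative of 13 (7S,8R,9R)
Conditions: MsCl (1.05 equiv), 2,4,6-collidine, CH2Cl2, −20 °C
Reagents that add atoms: methanesulfonyl chloride, CS(Cl)(=O)=O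
Why: site-selective sulfonylation: the propargylic C7–OH is the more acidic and much less hindered hydroxyl (C8–OH is flanked by the silylene-bearing C9), and the weak base collidine avoids the sulfene pathway and epoxide closure.

**Step 12**
Reactants: 15 (S)-2-hydroxy-2-methylbutanoic acid
Product: 16 (S)-2-acetoxy-2-methylbutanoic acid
Conditions: AcCl (neat), 45 °C; then H2O
Reagents that add atoms: acetyl chloride, CC(Cl)=O
Why: O-acetylation of the tertiary α-hydroxy acid; the quaternary stereocentre cannot epimerise.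

**Step 13**
Reactants: 14 7-O-mesyl diol; 16 (S)-2-acetoxy-2-methylbutanoic acid
Product: 18 8-O-[(2S)-2-acetoxy-2-methylbutanoyl] derivative of 14 (7S,8R,9R,2′S), via acid chloride 17 (not isolated)
Conditions: 16, (COCl)2, DMF (cat.), CH2Cl2, 0 °C → rt, evaporate; then 14, pyridine, DMAP (cat.), CH2Cl2, 0 °C → rt
Reagents that add atoms: none
Why: DMAP-catalysed acylation of the remaining secondary alcohol by the acid chloride (nucleophilic catalysis); the quaternary α-carbon of the acyl donor excludes ketene formation and racemisation, and pyridine is too weak a base to close an epoxide onto the mesylate.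

**Step 14**
Reactants: 18 ester mesylate
Product: 19 primary allylic alcohol (18 without the PMB group, free 6-OH)
Conditions: DDQ, CH2Cl2–pH 7 buffer (10:1), 0 °C
Reagents that add atoms: none
Why: oxidative PMB cleavage by DDQ (benzylic hydride abstraction, hydrolysis of the oxocarbenium ion) under buffered conditions should spare the silylene, esters, mesylate and olefins.

**Step 15**
Reactants: 19 primary allylic alcohol
Product: 20 (Z)-enal (C6 aldehyde of 19; 7S,8R,9R,2′S)
Conditions: MnO2, CH2Cl2, rt
Reagents that add atoms: none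
Why: MnO2 oxidises only the allylic primary alcohol and should do so without Z→E isomerisation of the neral-type enal.

**Step 16**
Reactants: 20 (Z)-enal propargylic mesylate
Product: 22 α-methylene-γ-lactone (9,14-O-silylene derivative of the 9-O-deacetyl-14-hydroxy target; 6R,7S,8S,9R,2′S), via macrocyclic alkynol 21 (not isolated)
Conditions: PdCl2(dppf) (10 mol%), InI (1.5 equiv), THF–HMPA (4:1), rt, syringe-pump addition of 20 to 3 mM; then AcOH (3 equiv), PdI2 (10 mol%), PBu3 (20 mol%), MeCN, CO (7 atm), 60 °C
Reagents that add atoms: carbon monoxide, [C-]#[O+]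
Why: Proposed new method: zerovalent palladium ionises the propargylic mesylate by anti SN2′ attack at the alkyne terminus, InI converts the allenylpalladium into an allenylindium of defined axial chirality, and this adds through a closed six-membered SE2′ transition state to the tethered (Z)-enal; after protonation of the indium alkoxide to alkynol 21, divalent palladium forms an alkoxycarbonyl complex from O6 and CO, inserts the pendant alkyne syn (forming C11–C12), and the vinylpalladium is protonated to the exocyclic methylene. The closest known reaction types are the Marshall propargylation of aldehydes with propargylic mesylates (PdCl2(dppf)/InI), the palladium/diethylzinc umpolung allylation that closes ten-membered germacrane rings, and the palladium-catalysed cyclocarbonylation of trans-2-ethynylcycloalkanols to trans-fused α-methylene-γ-lactones; telescoping them in one flask on a macrocyclising substrate is the new element. The ten-membered carbocycle closes by C6–C7 bond formation (SE2′ addition of C7 to the aldehyde carbon) and the lactone closes in 5-exo-dig mode by migratory insertion of C11≡C13 into the Pd–C12 bond. C7 is controlled by the configuration of the mesylate (net inversion, the new bond forms anti to the leaving group) and C6 by the chair-like SE2′ transition state, which places the alkenyl residue of the enal anti to C8 and so gives the anti adduct, that is the trans O6/C11 pair. The step needs ring closure to beat oligomerisation (syringe-pump dilution, and two Z olefins pre-bend the chain), needs carbonylation at O6 and not O8 (O8 already carries its ester), and needs the allylic C9–O bond to resist palladium (silylene instead of an ester).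

**Step 17**
Reactants: 22 α-methylene-γ-lactone silylene
Product: 23 9,14-diol (6R,7S,8S,9R,2′S)
Conditions: HF·pyridine, pyridine, THF, 0 °C → rt
Reagents that add atoms: none
Why: fluoride cleavage of the Si–O bonds under buffered conditions should leave the esters and the α-methylene lactone untouched.

**Step 18**
Reactants: 23 9,14-diol
Product: 24 9-hydroxy-14-al (9-O-deacetyl target)
Conditions: TEMPO (0.2 equiv), PhI(OAc)2, CH2Cl2, rt
Reagents that add atoms: none
Why: oxoammonium (TEMPO) oxidation selects the primary allylic alcohol over the secondary one and gives the enal in its stable geometry (CHO trans to C2).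

**Step 19**
Reactants: 24 9-hydroxy-14-al
Product: 25 target, (6R,7S,8S,9R)-9-acetoxy-8-[(2S)-2-acetoxy-2-methylbutanoyloxy]-14-oxogermacra-1(10)E,4Z,11(13)-trien-6,12-olide
Conditions: Ac2O, pyridine, CH2Cl2, 0 °C → rt
Reagents that add atoms: acetic anhydride, CC(=O)OC(C)=O
Why: acetylation of the remaining secondary allylic alcohol under mild pyridine conditions (no strong nucleophilic catalyst, to avoid SN2′ chemistry of the resulting allylic acetate).

**Compound list**
1 | nerol, (2Z)-3,7-dimethylocta-2,6-dien-1-ol | OC/C=C(/C)CCC=C(C)C | starting material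
2 | neryl 4-methoxybenzyl ether | COc1ccc(COC/C=C(/C)CCC=C(C)C)cc1 | intermediate
3 | 6,7-epoxide of 2 (racemic at the epoxide carbon) | COc1ccc(COC/C=C(/C)CCC2OC2(C)C)cc1 | intermediate
4 | (4Z)-6-[(4-methoxybenzyl)oxy]-4-methylhex-4-enal | COc1ccc(COC/C=C(/C)CCC=O)cc1 | intermediate
5 | ethyl (2Z,6Z)-2-iodo-8-[(4-methoxybenzyl)oxy]-6-methylocta-2,6-dienoate | COc1ccc(COC/C=C(/C)CC/C=C(/C(=O)OCC)I)cc1 | intermediate
6 | (2Z,6Z)-2-iodo-8-[(4-methoxybenzyl)oxy]-6-methylocta-2,6-dien-1-ol | COc1ccc(COC/C=C(/C)CC/C=C(/CO)I)cc1 | intermediate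
7 | 2,3-O-isopropylidene-D-erythronolactone, (3aR,6aR)-2,2-dimethyldihydrofuro[3,4-d][1,3]dioxol-4(3aH)-one | O=C1OC[C@H]2OC(C)(C)O[C@@H]12 | starting material
8 | 2,3-O-isopropylidene-D-erythrofuranose (lactol, both anomers) | OC1OC[C@H]2OC(C)(C)O[C@@H]12 | intermediate
9 | [(4R,5S)-5-ethynyl-2,2-dimethyl-1,3-dioxolan-4-yl]methanol | OC[C@H]1OC(C)(C)O[C@H]1C#C | intermediate
10 | (4S,5S)-5-ethynyl-2,2-dimethyl-1,3-dioxolane-4-carbaldehyde | O=C[C@H]1OC(C)(C)O[C@H]1C#C | intermediate
11 | (1R,2Z,6Z)-1-[(4R,5S)-5-ethynyl-2,2-dimethyl-1,3-dioxolan-4-yl]-2-(hydroxymethyl)-8-[(4-methoxybenzyl)oxy]-6-methylocta-2,6-dien-1-ol (7S,8R,9R) | COc1ccc(COC/C=C(/C)CC/C=C(/CO)[C@@H](O)[C@H]2OC(C)(C)O[C@H]2C#C)cc1 | intermediate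
12 | 9,14-O-(di-tert-butylsilanediyl) derivative of 11 (7S,8S,9R) | COc1ccc(COC/C=C(/C)CC/C=C2/CO[Si](C(C)(C)C)(C(C)(C)C)O[C@H]2[C@H]3OC(C)(C)O[C@H]3C#C)cc1 | intermediate
13 | 7,8-diol, 12 without the isopropylidene group (7S,8S,9R) | COc1ccc(COC/C=C(/C)CC/C=C2/CO[Si](C(C)(C)C)(C(C)(C)C)O[C@H]2[C@@H](O)[C@@H](O)C#C)cc1 | intermediate
14 | 7-O-methanesulfonyl derivative of 13 (7S,8R,9R) | COc1ccc(COC/C=C(/C)CC/C=C2/CO[Si](C(C)(C)C)(C(C)(C)C)O[C@H]2[C@@H](O)[C@@H](OS(C)(=O)=O)C#C)cc1 | intermediate
15 | (S)-2-hydroxy-2-methylbutanoic acid | OC(=O)[C@](C)(CC)O | starting material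
16 | (S)-2-acetoxy-2-methylbutanoic acid | OC(=O)[C@](C)(CC)OC(C)=O | intermediate
17 | (S)-2-acetoxy-2-methylbutanoyl chloride | ClC(=O)[C@](C)(CC)OC(C)=O | intermediate
18 | 8-O-[(2S)-2-acetoxy-2-methylbutanoyl] derivative of 14 (7S,8R,9R,2′S) | COc1ccc(COC/C=C(/C)CC/C=C2/CO[Si](C(C)(C)C)(C(C)(C)C)O[C@H]2[C@@H](OC(=O)[C@](C)(CC)OC(C)=O)[C@@H](OS(C)(=O)=O)C#C)cc1 | intermediate
19 | primary allylic alcohol, 18 without the PMB group | OC/C=C(/C)CC/C=C1/CO[Si](C(C)(C)C)(C(C)(C)C)O[C@H]1[C@@H](OC(=O)[C@](C)(CC)OC(C)=O)[C@@H](OS(C)(=O)=O)C#C | intermediate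
20 | (Z)-enal, C6 aldehyde of 19 (7S,8R,9R,2′S) | O=C/C=C(/C)CC/C=C1/CO[Si](C(C)(C)C)(C(C)(C)C)O[C@H]1[C@@H](OC(=O)[C@](C)(CC)OC(C)=O)[C@@H](OS(C)(=O)=O)C#C | intermediate
21 | macrocyclic alkynol: (1(10)Z,4Z)-cyclodecadiene with 6-OH, 7-ethynyl (trans), 8-ester and 9,14-silylene (6R,7S,8S,9R,2′S) | O[C@@H]1/C=C(/C)CC/C=C2/CO[Si](C(C)(C)C)(C(C)(C)C)O[C@H]2[C@@H](OC(=O)[C@](C)(CC)OC(C)=O)[C@H]1C#C | intermediate
22 | α-methylene-γ-lactone, 9,14-O-(di-tert-butylsilanediyl) derivative of 23 (6R,7S,8S,9R,2′S) | C=C1C(=O)O[C@@H]2/C=C(/C)CC/C=C3/CO[Si](C(C)(C)C)(C(C)(C)C)O[C@H]3[C@@H](OC(=O)[C@](C)(CC)OC(C)=O)[C@@H]12 | intermediate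
23 | 9,14-diol (9-O-deacetyl-14-hydroxy analogue of the target) | C=C1C(=O)O[C@@H]2/C=C(/C)CC/C=C(/CO)[C@@H](O)[C@@H](OC(=O)[C@](C)(CC)OC(C)=O)[C@@H]12 | intermediate
24 | 9-hydroxy-14-al (9-O-deacetyl target) | C=C1C(=O)O[C@@H]2/C=C(/C)CC/C=C(/C=O)[C@@H](O)[C@@H](OC(=O)[C@](C)(CC)OC(C)=O)[C@@H]12 | intermediate
25 | target, (6R,7S,8S,9R)-9-acetoxy-8-[(2S)-2-acetoxy-2-methylbutanoyloxy]-14-oxogermacra-1(10)E,4Z,11(13)-trien-6,12-olide | C=C1C(=O)O[C@@H]2/C=C(/C)CC/C=C(/C=O)[C@@H](OC(C)=O)[C@@H](OC(=O)[C@](C)(CC)OC(C)=O)[C@@H]12 | target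

**Step count and risks**
Total step count: 19. Longest linear sequence: 15 steps (steps 1–4, 8–11, 13–19).

Steps most likely to fail:

1. Step 16 (Proposed new method). Ring closure may be outrun by oligomerisation or by 1,4-elimination of the C8 acyloxy group from the allenylmetal. The macrocyclic transition state may erode the anti selectivity. Carried-over zerovalent palladium and InI may ionise allylic C–O bonds during the carbonylation stage, so that the two stages do not telescope. The fallback sets out from 20 and returns at 22. Only the addition stage is run, under the conditions published for propargylic mesylates (PdCl2(dppf), InI, THF–HMPA) at high dilution, and alkynol 21 is isolated. Its hydroxyl is converted with COCl2/pyridine and then PhSeH into the Se-phenyl selenocarbonate F1. Slow addition of Bu3SnH with AIBN in benzene at 80 °C should then generate the alkoxycarbonyl radical, which closes 5-exo-dig onto the alkyne (the same C11–C12 bond, made by a radical instead of an organopalladium insertion), and the vinyl radical is reduced to give 22.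

2. Step 8. The vinylchromium addition may show poor facial selectivity at the α-alkoxy aldehyde (Felkin–Anh against chelation), giving both C9 epimers. The fallback sets out from 6 and returns at 11, and sets C9 by ketone reduction instead of by C–C bond formation. Compound 6 is silylated (tBuMe2SiCl, imidazole) to the silyl ether F2, which is coupled with 10 under the same CrCl2/NiCl2 conditions to the C9-epimeric alcohols F3. Both epimers are oxidised with Dess–Martin periodinane to the single enone F4. Chelation-controlled reduction (Zn(BH4)2, Et2O, −30 °C; zinc bridges the ketone and the dioxolane oxygen and hydride enters anti to C7) should give the 8,9-anti alcohol F5, and Bu4NF removes the silyl group to give 11.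

3. Step 11. The sulfonylation may not discriminate between the two secondary hydroxyls, or may go on to the bis-mesylate, and the β-hydroxy mesylate may degrade during the slow acylation that follows. The fallback sets out from 13 and returns at 18, and reverses the order of the two O-functionalisations through a correctable protection. The propargylic hydroxyl is silylated selectively (Et3SiCl, imidazole, DMF, −40 °C; wrong isomers can be desilylated and recycled) to the 7-O-triethylsilyl ether F6. O8 is then acylated with acid chloride 17 (pyridine, DMAP), now under forcing conditions if needed, to the ester F7. The triethylsilyl group is removed (pyridinium p-toluenesulfonate, MeOH, 0 °C) to the 7-hydroxy ester F8, and the only free hydroxyl is mesylated (MsCl, Et3N, −20 °C) to give 18.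

**Further compounds**
F1 | step 16 | Se-phenyl selenocarbonate of alkynol 21 | O=C([Se]c1ccccc1)O[C@@H]1/C=C(/C)CC/C=C2/CO[Si](C(C)(C)C)(C(C)(C)C)O[C@H]2[C@@H](OC(=O)[C@](C)(CC)OC(C)=O)[C@H]1C#C
F2 | step 8 | tert-butyldimethylsilyl ether of 6 | COc1ccc(COC/C=C(/C)CC/C=C(/CO[Si](C)(C)C(C)(C)C)I)cc1
F3 | step 8 | C9-epimeric allylic alcohols (14-O-silyl analogue of 11, C9 undefined) | COc1ccc(COC/C=C(/C)CC/C=C(/CO[Si](C)(C)C(C)(C)C)C(O)[C@H]2OC(C)(C)O[C@H]2C#C)cc1
F4 | step 8 | C9 enone | COc1ccc(COC/C=C(/C)CC/C=C(/CO[Si](C)(C)C(C)(C)C)C(=O)[C@H]2OC(C)(C)O[C@H]2C#C)cc1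
F5 | step 8 | (9R)-alcohol, 14-O-tert-butyldimethylsilyl ether of 11 | COc1ccc(COC/C=C(/C)CC/C=C(/CO[Si](C)(C)C(C)(C)C)[C@@H](O)[C@H]2OC(C)(C)O[C@H]2C#C)cc1
F6 | step 11 | 7-O-triethylsilyl ether of 13 | COc1ccc(COC/C=C(/C)CC/C=C2/CO[Si](C(C)(C)C)(C(C)(C)C)O[C@H]2[C@@H](O)[C@@H](O[Si](CC)(CC)CC)C#C)cc1
F7 | step 11 | 8-O-[(2S)-2-acetoxy-2-methylbutanoyl] derivative of F6 | COc1ccc(COC/C=C(/C)CC/C=C2/CO[Si](C(C)(C)C)(C(C)(C)C)O[C@H]2[C@@H](OC(=O)[C@](C)(CC)OC(C)=O)[C@@H](O[Si](CC)(CC)CC)C#C)cc1
F8 | step 11 | 7-hydroxy 8-ester (F7 without the triethylsilyl group) | COc1ccc(COC/C=C(/C)CC/C=C2/CO[Si](C(C)(C)C)(C(C)(C)C)O[C@H]2[C@@H](OC(=O)[C@](C)(CC)OC(C)=O)[C@@H](O)C#C)cc1
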